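(Its constants are assumed; no experiment stands behind them.)

Per hour is the unit to think in here: I reckon the fraction of the remaining Sub that Rgt turns into Pdt2 each hour.

    Sub ⇌ Imd (K1 = 0.048, k1 = 0.101 h⁻¹, Ea1 = 111 kJ mol⁻¹, ΔH1 = 17.0 kJ mol⁻¹)
    Spx ⇌ Rgt, rate k2*(csat - [Rgt]) (k2 = 0.313 h⁻¹, csat = 8.1 mM)
    Rgt + Imd → Pdt2 (k3 = 20.6 M⁻¹ h⁻¹, Ea3 = 78.0 kJ mol⁻¹)
    2 Sub → Pdt (k4 = 0.00248 M⁻¹ h⁻¹, Ea4 = 81.0 kJ mol⁻¹)
    (constants at 70 °C)

all flasks: Sub 0.050 M; Spx 8.1 mM (held); time 3.0 d
- dusk: temperature 70 °C
- winter: temperature 50 °C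

1. the best flask by amount of Pdt2, in percent of the Sub charged; "all alike" if 1.5 percentage points covers them all (dusk / winter / all alike)
2. amount of Pdt2 at the end, in percent of the Sub charged, dusk
3. amount of Pdt2 at the end, in percent of the Sub charged, winter

- percentages count the Sub that a species holds: one Pdt counts as two
- two of one species on the left: rate k times its square, two consumed each time
- at the start none of Rgt is dissolved
- the constants hold at 70 °C; other temperatures follow from the activation energies and enthalpies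

Sub and Imd relax with a half-life of 0.314 h, much shorter than the run, so I treat them as one pool. Its fraction of the charge falls exponentially. I call the pseudo-first-order constant of that fall the drain λ: the fraction of the pool that becomes Pdt2 each hour.

The bench rule I try first takes dissolved Rgt in this flask to sit at saturation. Rgt fills in about 3.19 h, far shorter than the run. With forward constant f, back constant r and capture κ of Imd by saturated Rgt, dusk gives:

f = 0.101 h⁻¹, r = f/K = 2.10 h⁻¹, κ = 0.167 h⁻¹

λ = κ·f/(f + r + κ) = 0.00710 h⁻¹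

Pdt2 = 1 − exp(−λt) = 40.0%

The rule's border is the ratio b of Rgt demand at the charge to the largest gas supply:

b = λ·cA/(transfer coefficient·csat) = 0.140

Balancing supply against demand puts Rgt near csat/(1 + b), and λ shrinks nearly in step, so dusk has:

λ = 0.00623 h⁻¹, Pdt2 = 36.2%

The step from Sub to Pdt starts at 2.48 × 10⁻⁴ h⁻¹, below this drain, so I drop it. Holding the gas constants fixed, I cool the others for winter:

f = 0.00909 h⁻¹, K = 0.0332, κ = 0.0307 h⁻¹

λ = 8.91 × 10⁻⁴ h⁻¹, b = 0.0176

Pdt2 = 6.11%

My choice is dusk.

The forecast also names dusk, with 35.5% (33.5% to 37.5%) for dusk and 5.7% (5.1% to 6.3%) for winter. It reckons “With about 3 h of start-up lag”, and its dusk figure stands below mine.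

The simulation gives dusk, with 35.7% of Pdt2 in dusk and 5.75% in winter. Dusk holds Rgt at 0.00742 M at 3.00 d, below 8.1 mM. A neighbouring flask is dusk with 0.20 M of Sub. For it I reckon b at 0.560, λ at 0.00455 h⁻¹, and Pdt2 at 28.0%. That flask reads 28.3%, with Rgt at 0.00583 M.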